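The C3–C4 bond of ring A is the one disconnection on which the route rests. The cis-1,2-diol formed by the secondary C3 carbinol and the tertiary, methyl-bearing C4 carbinol, flanking the C5=C6 double bond, is the signature of a reductive coupling between a C3 aldehyde and a C4 methyl ketone. In one operation SmI2 forges that bond, closes ring A and sets both oxygen-bearing stereocentres on the β face. The precursor is a carvone-derived cyclohexene that already holds the C10 quaternary methyl, the C7 side chain as a silyl-protected allylic alcohol, a three-carbon aldehyde arm on C10 and an acetyl group on C5 of the ring alkene.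

Key step: step 9

Remark: bicyclic compounds carry eudesmane numbering (C14 on C10, C15 on C4, C11–C13 in the side chain; β is the face of the C10 methyl), and the C12 hydroxyl is assumed to be best carried as its tert-butyldiphenylsilyl ether, which tolerates the acidic unmasking of the acetyl group in step 8.

Step 1
Reactants: 1 (R)-(−)-carvone
Product: 2 (5R)-5-(3-chloroprop-1-en-2-yl)-2-methylcyclohex-2-en-1-one (10-chlorocarvone)
Conditions: Ca(OCl)2, CO2 (dry ice), CH2Cl2/H2O, 0 °C
Reagents that add atoms: calcium hypochlorite, [Ca+2].[O-]Cl.[O-]Cl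
Why: Ene-type allylic chlorination by HOCl generated in the flask should attack only the electron-rich 1,1-disubstituted alkene and leave the conjugated enone and the C5 stereocentre untouched.

Step 2
Reactants: 2 10-chlorocarvone
Product: 4 (5R)-5-(3-hydroxyprop-1-en-2-yl)-2-methylcyclohex-2-en-1-one (10-hydroxycarvone), via allylic acetate 3 (not isolated)
Conditions: KOAc, Bu4NI (cat.), DMF, 60 °C; then MeOH, K2CO3 (0.2 equiv), rt
Reagents that add atoms: potassium acetate, CC(=O)[O-].[K+]
Why: SN2 displacement of the primary allylic chloride by acetate (direct and allylically transposed attack give the same product) followed by base-catalysed transesterification should free the primary allylic alcohol.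

Step 3
Reactants: 4 10-hydroxycarvone
Product: 5 (5R)-5-[3-(tert-butyldiphenylsilyloxy)prop-1-en-2-yl]-2-methylcyclohex-2-en-1-one
Conditions: TBDPSCl, imidazole, CH2Cl2, 0 °C → rt
Reagents that add atoms: tert-butyl(chloro)diphenylsilane, CC(C)(C)[Si](Cl)(c1ccccc1)c1ccccc1
Why: Standard silylation of a primary alcohol gives a bulky silyl ether that should withstand the hydride, base, mild acid, palladium and SmI2 steps that follow.

Step 4
Reactants: 5 silyl ether of 10-hydroxycarvone
Product: 6 (5R)-5-[3-(tert-butyldiphenylsilyloxy)prop-1-en-2-yl]-2-methylcyclohexan-1-one (both C2 epimers)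
Conditions: LiBH(s-Bu)3, THF, −78 °C; then H2O, −78 °C → rt
Reagents that add atoms: none
Why: Conjugate hydride reduction of the β-unsubstituted cyclohexenone by the bulky trialkylborohydride should give the saturated ketone after protonation of the enolate; the C2 epimers are both usable because C2 becomes trigonal in step 5, and the isolated alkene is inert.

Step 5
Reactants: 6 2-methylcyclohexanone with the silyloxy side chain; 7 methyl acrylate
Product: 10 methyl 3-[(1S,4R)-4-[3-(tert-butyldiphenylsilyloxy)prop-1-en-2-yl]-1-methyl-2-oxocyclohexyl]propanoate, via ketimine 8 (not isolated), via adduct imine 9 (not isolated)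
Conditions: (R)-1-phenylethylamine, p-TsOH (cat.), toluene, reflux (Dean–Stark); then 7, hydroquinone (cat.), THF, 60 °C; then 10% aq. AcOH, THF, rt
Reagents that add atoms: water, O
Why: Asymmetric Michael addition of a chiral imine: the more substituted secondary enamine tautomer should add to the acrylate in an aza-ene-like transition state on the face not shielded by the phenyl group of the (R)-auxiliary, which sets the quaternary carbon (S) with the ester arm trans to the C4 side chain, and mild acid hydrolysis returns the ketone.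

Step 6
Reactants: 10 keto ester
Product: 11 methyl 3-[(1S,4R)-4-[3-(tert-butyldiphenylsilyloxy)prop-1-en-2-yl]-1-methyl-2-(trifluoromethylsulfonyloxy)cyclohex-2-en-1-yl]propanoate
Conditions: KN(SiMe3)2 (1.05 equiv), THF, −78 °C; then PhNTf2, −78 → 0 °C
Reagents that add atoms: N-phenylbis(trifluoromethanesulfonimide), O=S(=O)(N(c1ccccc1)S(=O)(=O)C(F)(F)F)C(F)(F)F
Why: Kinetic deprotonation at the only enolisable α-carbon of the ketone (more acidic than the ester α-position) and O-sulfonylation of the enolate should give a single regioisomer of the enol triflate.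

Step 7
Reactants: 11 enol triflate ester
Product: 12 3-[(1S,4R)-4-[3-(tert-butyldiphenylsilyloxy)prop-1-en-2-yl]-1-methyl-2-(trifluoromethylsulfonyloxy)cyclohex-2-en-1-yl]propanal
Conditions: i-Bu2AlH (1.1 equiv), CH2Cl2, −78 °C; then aq. potassium sodium tartrate
Reagents that add atoms: none
Why: Partial reduction of the methyl ester at −78 °C should stop at the aluminium hemiacetal, which releases the aldehyde on work-up; the enol triflate and silyl ether are inert, and the reduction is placed here because no ketone is yet present to compete.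

Step 8
Reactants: 12 triflate aldehyde; 13 tributyl(1-ethoxyvinyl)stannane
Product: 15 3-[(1S,4R)-2-acetyl-4-[3-(tert-butyldiphenylsilyloxy)prop-1-en-2-yl]-1-methylcyclohex-2-en-1-yl]propanal, via ethoxydiene aldehyde 14 (not isolated)
Conditions: Pd(PPh3)4 (5 mol%), CuI (10 mol%), LiCl (3 equiv), DMF, 70 °C; then 1 M HCl, THF, 0 °C, 15 min
Reagents that add atoms: water, O
Why: Stille coupling (LiCl and CuI assist the hindered triflate) should install the 1-ethoxyvinyl group as a masked acetyl, and brief dilute acid should hydrolyse the 2-ethoxydiene to the methyl enone without touching the aldehyde, the silyl ether or the C7 stereocentre.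

Step 9
Reactants: 15 keto aldehyde
Product: 16 12-(tert-butyldiphenylsilyloxy)eudesma-5,11(13)-diene-3β,4β-diol, (3S,4R,7R,10S)
Conditions: SmI2 (2.5 equiv, 0.1 M in THF), t-BuOH (2 equiv), THF (0.01 M in 15), −78 °C → rt; aq. NaHCO3 work-up
Reagents that add atoms: none
Why: SmI2 should reduce the unhindered aldehyde to a samarium ketyl that adds to the samarium-bound C4 ketone carbon, and a second electron gives a trivalent-samarium diolate that t-BuOH protonates. The closest known reaction type is the SmI2-mediated intramolecular pinacol cyclisation of keto aldehydes to cis-cycloalkane-1,2-diols. Ring A closes by 6-exo-trig attack of C3 on the C4 carbonyl. C3 is controlled by the samarium bridge between the two oxygens, which holds them cis; C4 is controlled by the chair-like closure, in which the C10 methyl is necessarily axial on the forming ring, so the C4 methyl goes equatorial to avoid it and the C4 oxygen goes axial on the β face. The step needs 1,2-coupling in preference to 1,4-coupling or simple reduction: the propanal arm is pseudo-equatorial on ring B when the C7 side chain is equatorial, so it reaches C4 but not C6, bonding to C6 would need both groups axial and would build a bicyclo[3.3.1] bridge, and omitting HMPA keeps the reductant too weak to reduce the twisted enone directly.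

Step 10
Reactants: 16 cis-diol; 17 angelic acid
Product: 19 12-(tert-butyldiphenylsilyloxy)-4β-hydroxyeudesma-5,11(13)-dien-3β-yl (Z)-2-methylbut-2-enoate, via mixed anhydride 18 (not isolated)
Conditions: 17, 2,4,6-trichlorobenzoyl chloride, Et3N, toluene, rt; then 16, toluene, 80 °C
Reagents that add atoms: none
Why: Yamaguchi-type esterification without DMAP: the equatorial secondary C3 hydroxyl should attack the unhindered angeloyl carbonyl of the mixed anhydride, conditions under which the (Z)-2-methylbut-2-enoyl group is transferred without isomerisation to the tiglate, while the tertiary C4 hydroxyl stays free.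

Step 11
Reactants: 19 angelate silyl ether
Product: 20 4β,12-dihydroxyeudesma-5,11(13)-dien-3β-yl (Z)-2-methylbut-2-enoate
Conditions: Bu4NF, AcOH (1:1), THF, 0 °C → rt
Reagents that add atoms: none
Why: Fluoride-mediated desilylation; buffering with AcOH should suppress acyl migration, angelate isomerisation and ionisation of the tertiary allylic alcohol.

Step 12
Reactants: 20 allylic alcohol
Product: 21 4β-hydroxy-12-oxoeudesma-5,11(13)-dien-3β-yl (Z)-2-methylbut-2-enoate
Conditions: MnO2 (activated, excess), CH2Cl2, rt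
Reagents that add atoms: none
Why: MnO2 should oxidise only the primary allylic alcohol to the 2-substituted acrolein; the tertiary allylic alcohol cannot be oxidised and the neutral medium should not move the 11(13) double bond into conjugation.

Step 13
Reactants: 21 enal
Product: 22 3β-[(Z)-2-methylbut-2-enoyloxy]-4β-hydroxyeudesma-5,11(13)-dien-12-oic acid
Conditions: NaClO2, NaH2PO4, 2-methyl-2-butene, t-BuOH/H2O, 0 °C → rt
Reagents that add atoms: sodium chlorite, [Na+].[O-]Cl=O
Why: Pinnick oxidation should convert the enal into the acrylic acid at about pH 4, with 2-methyl-2-butene trapping the HOCl formed so that the alkenes are not chlorinated.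

Step 14
Reactants: 22 acrylic acid
Product: 23 methyl 3β-[(Z)-2-methylbut-2-enoyloxy]-4β-hydroxyeudesma-5,11(13)-dien-12-oate, (3S,4R,7R,10S), the target
Conditions: Me3SiCHN2 (2 M in hexanes), MeOH/toluene (1:4), 0 °C
Reagents that add atoms: trimethylsilyldiazomethane, C[Si](C)(C)C=[N+]=[N-]
Why: Methyl esterification with trimethylsilyldiazomethane and methanol is fast and neutral, so neither the angelate geometry nor the skipped diene should be disturbed.

Compound list
1 | (R)-(−)-carvone, (5R)-2-methyl-5-(prop-1-en-2-yl)cyclohex-2-en-1-one | CC1=CC[C@@H](C(C)=C)CC1=O | starting material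
2 | (5R)-5-(3-chloroprop-1-en-2-yl)-2-methylcyclohex-2-en-1-one | CC1=CC[C@@H](C(CCl)=C)CC1=O | intermediate
3 | (5R)-5-(3-acetoxyprop-1-en-2-yl)-2-methylcyclohex-2-en-1-one (not isolated) | CC1=CC[C@@H](C(COC(C)=O)=C)CC1=O | intermediate
4 | (5R)-5-(3-hydroxyprop-1-en-2-yl)-2-methylcyclohex-2-en-1-one | CC1=CC[C@@H](C(CO)=C)CC1=O | intermediate
5 | (5R)-5-[3-(tert-butyldiphenylsilyloxy)prop-1-en-2-yl]-2-methylcyclohex-2-en-1-one | CC1=CC[C@@H](C(CO[Si](c2ccccc2)(c2ccccc2)C(C)(C)C)=C)CC1=O | intermediate
6 | (5R)-5-[3-(tert-butyldiphenylsilyloxy)prop-1-en-2-yl]-2-methylcyclohexan-1-one, C2 epimer mixture | CC1CC[C@@H](C(CO[Si](c2ccccc2)(c2ccccc2)C(C)(C)C)=C)CC1=O | intermediate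
7 | methyl acrylate | C=CC(=O)OC | starting material
8 | N-[(1R)-1-phenylethyl] ketimine of 6 (not isolated) | C[C@H](c1ccccc1)N=C1C[C@H](C(=C)CO[Si](c2ccccc2)(c2ccccc2)C(C)(C)C)CCC1C | intermediate
9 | N-[(1R)-1-phenylethyl] ketimine of keto ester 10 (not isolated) | C[C@H](c1ccccc1)N=C1C[C@H](C(=C)CO[Si](c2ccccc2)(c2ccccc2)C(C)(C)C)CC[C@@]1(C)CCC(=O)OC | intermediate
10 | methyl 3-[(1S,4R)-4-[3-(tert-butyldiphenylsilyloxy)prop-1-en-2-yl]-1-methyl-2-oxocyclohexyl]propanoate | O=C1C[C@H](C(=C)CO[Si](c2ccccc2)(c2ccccc2)C(C)(C)C)CC[C@@]1(C)CCC(=O)OC | intermediate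
11 | methyl 3-[(1S,4R)-4-[3-(tert-butyldiphenylsilyloxy)prop-1-en-2-yl]-1-methyl-2-(trifluoromethylsulfonyloxy)cyclohex-2-en-1-yl]propanoate | O=S(=O)(OC1=C[C@H](C(=C)CO[Si](c2ccccc2)(c2ccccc2)C(C)(C)C)CC[C@@]1(C)CCC(=O)OC)C(F)(F)F | intermediate
12 | 3-[(1S,4R)-4-[3-(tert-butyldiphenylsilyloxy)prop-1-en-2-yl]-1-methyl-2-(trifluoromethylsulfonyloxy)cyclohex-2-en-1-yl]propanal | O=S(=O)(OC1=C[C@H](C(=C)CO[Si](c2ccccc2)(c2ccccc2)C(C)(C)C)CC[C@@]1(C)CCC=O)C(F)(F)F | intermediate
13 | tributyl(1-ethoxyvinyl)stannane | CCOC(=C)[Sn](CCCC)(CCCC)CCCC | starting material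
14 | 3-[(1S,4R)-4-[3-(tert-butyldiphenylsilyloxy)prop-1-en-2-yl]-2-(1-ethoxyvinyl)-1-methylcyclohex-2-en-1-yl]propanal (not isolated) | CCOC(=C)C1=C[C@H](C(=C)CO[Si](c2ccccc2)(c2ccccc2)C(C)(C)C)CC[C@@]1(C)CCC=O | intermediate
15 | 3-[(1S,4R)-2-acetyl-4-[3-(tert-butyldiphenylsilyloxy)prop-1-en-2-yl]-1-methylcyclohex-2-en-1-yl]propanal | CC(=O)C1=C[C@H](C(=C)CO[Si](c2ccccc2)(c2ccccc2)C(C)(C)C)CC[C@@]1(C)CCC=O | intermediate
16 | 12-(tert-butyldiphenylsilyloxy)eudesma-5,11(13)-diene-3β,4β-diol, (3S,4R,7R,10S) | C=C(CO[Si](c1ccccc1)(c1ccccc1)C(C)(C)C)[C@H]1C=C2[C@](C)(CC[C@H](O)[C@]2(C)O)CC1 | intermediate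
17 | angelic acid, (Z)-2-methylbut-2-enoic acid | C/C=C(/C)C(=O)O | starting material
18 | (Z)-2-methylbut-2-enoic 2,4,6-trichlorobenzoic anhydride (not isolated) | C/C=C(/C)C(=O)OC(=O)c1c(Cl)cc(Cl)cc1Cl | intermediate
19 | 12-(tert-butyldiphenylsilyloxy)-4β-hydroxyeudesma-5,11(13)-dien-3β-yl (Z)-2-methylbut-2-enoate | C=C(CO[Si](c1ccccc1)(c1ccccc1)C(C)(C)C)[C@H]1C=C2[C@](C)(CC[C@H](OC(=O)/C(C)=C\C)[C@]2(C)O)CC1 | intermediate
20 | 4β,12-dihydroxyeudesma-5,11(13)-dien-3β-yl (Z)-2-methylbut-2-enoate | C=C(CO)[C@H]1C=C2[C@](C)(CC[C@H](OC(=O)/C(C)=C\C)[C@]2(C)O)CC1 | intermediate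
21 | 4β-hydroxy-12-oxoeudesma-5,11(13)-dien-3β-yl (Z)-2-methylbut-2-enoate | C=C(C=O)[C@H]1C=C2[C@](C)(CC[C@H](OC(=O)/C(C)=C\C)[C@]2(C)O)CC1 | intermediate
22 | 3β-[(Z)-2-methylbut-2-enoyloxy]-4β-hydroxyeudesma-5,11(13)-dien-12-oic acid | C=C(C(=O)O)[C@H]1C=C2[C@](C)(CC[C@H](OC(=O)/C(C)=C\C)[C@]2(C)O)CC1 | intermediate
23 | methyl 3β-[(Z)-2-methylbut-2-enoyloxy]-4β-hydroxyeudesma-5,11(13)-dien-12-oate, (3S,4R,7R,10S) | C=C(C(=O)OC)[C@H]1C=C2[C@](C)(CC[C@H](OC(=O)/C(C)=C\C)[C@]2(C)O)CC1 | target

Total step count: 14. Longest linear sequence: 14 steps, from 1 to 23.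

Steps most likely to fail

Step 9. Electron transfer to the conjugated ketone may compete with ketyl formation at the aldehyde and divert material into conjugate reduction or bonding at C6; the aldehyde may simply be reduced; facial control at C4 may be incomplete. The fallback sets out from 15 and forms the same C3–C4 bond by polar addition instead of reductive coupling. An N-heterocyclic-carbene-catalysed intramolecular crossed benzoin reaction (2-mesityl-6,7-dihydro-5H-pyrrolo[2,1-c][1,2,4]triazol-2-ium chloride, Et3N, THF/t-BuOH, rt) should add the aldehyde-derived acyl anion equivalent to the methyl ketone and give the ketol 12-(tert-butyldiphenylsilyloxy)-4β-hydroxyeudesma-5,11(13)-dien-3-one F1. Reduction of its C3 ketone with NaBH4 (MeOH, −40 °C), by axial hydride delivery from the α face, should give the equatorial 3β alcohol and so return to the route at 16.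

Step 10. The angeloyl unit may isomerise to the tigloyl geometry during acyl activation, or acylation next to the tertiary carbinol may be too slow at a temperature the diol tolerates. The fallback sets out from 16 and builds the Z double bond on the substrate. Esterification of the C3 hydroxyl with 2-[bis(2,2,2-trifluoroethoxy)phosphoryl]propanoic acid (DCC, DMAP cat., CH2Cl2) should give 12-(tert-butyldiphenylsilyloxy)-4β-hydroxyeudesma-5,11(13)-dien-3β-yl 2-[bis(2,2,2-trifluoroethoxy)phosphoryl]propanoate F2. Still–Gennari olefination with acetaldehyde (KN(SiMe3)2, 18-crown-6, THF, −78 °C) should then give the Z-trisubstituted enoate and return to the route at 19.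

Step 8. Oxidative addition and transmetallation at the triflate flanked by the quaternary carbon may be slow, allowing protodetriflation, and the dienyl ether may be lost before controlled hydrolysis. The fallback sets out from 11, replaces steps 7 and 8, and returns at 15.
- Nozaki–Hiyama–Kishi coupling with acetaldehyde (CrCl2, NiCl2 cat., DMF, rt) should give methyl 3-[(1S,4R)-4-[3-(tert-butyldiphenylsilyloxy)prop-1-en-2-yl]-2-(1-hydroxyethyl)-1-methylcyclohex-2-en-1-yl]propanoate F3.
- LiAlH4 (THF, 0 °C) should reduce the ester to 3-[(1S,4R)-4-[3-(tert-butyldiphenylsilyloxy)prop-1-en-2-yl]-2-(1-hydroxyethyl)-1-methylcyclohex-2-en-1-yl]propan-1-ol F4.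
- Oxidation of both hydroxyls with Dess–Martin periodinane (NaHCO3, CH2Cl2, rt) should give 15.

Further compounds
F1 | step 9 | 12-(tert-butyldiphenylsilyloxy)-4β-hydroxyeudesma-5,11(13)-dien-3-one | C=C(CO[Si](c1ccccc1)(c1ccccc1)C(C)(C)C)[C@H]1C=C2[C@](C)(CCC(=O)[C@]2(C)O)CC1
F2 | step 10 | 12-(tert-butyldiphenylsilyloxy)-4β-hydroxyeudesma-5,11(13)-dien-3β-yl 2-[bis(2,2,2-trifluoroethoxy)phosphoryl]propanoate (both epimers at the phosphonate carbon) | C=C(CO[Si](c1ccccc1)(c1ccccc1)C(C)(C)C)[C@H]1C=C2[C@](C)(CC[C@H](OC(=O)C(C)P(=O)(OCC(F)(F)F)OCC(F)(F)F)[C@]2(C)O)CC1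
F3 | step 8 | methyl 3-[(1S,4R)-4-[3-(tert-butyldiphenylsilyloxy)prop-1-en-2-yl]-2-(1-hydroxyethyl)-1-methylcyclohex-2-en-1-yl]propanoate (both carbinol epimers) | CC(O)C1=C[C@H](C(=C)CO[Si](c2ccccc2)(c2ccccc2)C(C)(C)C)CC[C@@]1(C)CCC(=O)OC
F4 | step 8 | 3-[(1S,4R)-4-[3-(tert-butyldiphenylsilyloxy)prop-1-en-2-yl]-2-(1-hydroxyethyl)-1-methylcyclohex-2-en-1-yl]propan-1-ol (both carbinol epimers) | CC(O)C1=C[C@H](C(=C)CO[Si](c2ccccc2)(c2ccccc2)C(C)(C)C)CC[C@@]1(C)CCCO
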